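**Retrosynthetic overview**
- Target ⇐ Tsuji–Trost C-prenylation (zerovalent palladium) of a mono-prenyl spiro acylphloroglucinol ⇐ Claisen closure of ring A ⇐ acylation of a prenyl-diketone dianion (C12 fragment) by a bridged lactone ester (C16 fragment).
- Bridged lactone ester ⇐ manganese-catalysed dehydrogenative 6-endo carbolactonisation (malonate C–H + isopropenyl alkene + ester C=O), which closes the cyclohexane and makes the quaternary (later spiro) carbon and the C4–O bond.
- Its precursor ⇐ MeMgBr addition and malonate Michael addition to an exo-methylene cyclopentanone ⇐ Mannich base from rhodium-catalysed asymmetric conjugate isopropenylation of cyclopentenone with enolate trapping.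
- Ring order: cyclopentane (bought as cyclopentenone) → cyclohexane with lactone bridge → ring A last; one prenyl arrives with the diketone fragment, the second in the final step.

Assumption: ring A enols are written in one tautomer (as in the target SMILES); hydrindane positions are C1–C7a, ring A positions are C1'–C6' (C6' = spiro carbon = hydrindane C6, C1' = ketone next to the diprenyl carbon C2', C4' = acyl-bearing carbon).

**Step 1**
Reactants: 1 cyclopent-2-en-1-one; 2 isopropenylmagnesium bromide
Product: 5 (2R,3R)-2-[(dimethylamino)methyl]-3-(prop-1-en-2-yl)cyclopentan-1-one, via B-isopropenyl-9-BBN 3 (not isolated), via boron enolate 4 (not isolated)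
Conditions: 2, B-bromo-9-BBN, THF, −78 °C → rt; then 1, [Rh(OMe)(cod)]2 (1.5 mol %), (R)-BINAP (3.3 mol %), toluene, 80 °C; then CH2=NMe2+ I−, THF–DMSO, 0 °C → rt; aq. NaHCO3
Reagents that add atoms: dimethylmethylideneammonium iodide (Eschenmoser's salt), C=[N+](C)C.[I-]; B-bromo-9-BBN, BrB1C2CCCC1CCC2 (its boron unit is carried only in 3 and 4)
Why: Hayashi–Miyaura-type asymmetric 1,4-addition with a monovalent rhodium/(R)-BINAP catalyst under aprotic conditions sets C3 as R in the carborhodation step (ligand sense by analogy with cyclopentenone additions) and leaves a regiodefined boron enolate, which a Hooz-type Mannich reaction alkylates at C2 anti to the isopropenyl group (trans; C2 is in any case epimerisable).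

**Step 2**
Reactants: 6 malonic acid
Product: 7 diisopropyl malonate
Conditions: iPrOH (excess), H2SO4 (cat.), toluene, reflux, Dean–Stark
Reagents that add atoms: propan-2-ol, CC(C)O
Why: Fischer esterification driven by azeotropic water removal; the bulky isopropyl esters later resist Grignard attack and leave the lactone as the most electrophilic carbonyl.

**Step 3**
Reactants: 5 (2R,3R)-2-[(dimethylamino)methyl]-3-(prop-1-en-2-yl)cyclopentan-1-one; 7 diisopropyl malonate
Product: 10 diisopropyl 2-{[(1S,5R)-2-oxo-5-(prop-1-en-2-yl)cyclopentyl]methyl}propanedioate, via Mannich methiodide 8 (not isolated), via exo-methylene enone 9 (not isolated)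
Conditions: MeI, THF, rt; then 7 (1.5 equiv), NaH (1.2 equiv), THF, 0 °C → rt; aq. NH4Cl
Reagents that add atoms: iodomethane, CI (its methyl is carried only in 8)
Why: Quaternisation and E1cB (Hofmann-type) elimination of the Mannich base release the exo-methylene enone in situ, the malonate anion adds in a Michael reaction, and the α-centre equilibrates under the basic conditions to the trans isomer.

**Step 4**
Reactants: 10 diisopropyl 2-{[(1S,5R)-2-oxo-5-(prop-1-en-2-yl)cyclopentyl]methyl}propanedioate
Product: 11 diisopropyl 2-{[(1S,2R,5R)-2-hydroxy-2-methyl-5-(prop-1-en-2-yl)cyclopentyl]methyl}propanedioate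
Conditions: MeMgBr (3 equiv), LaCl3·2LiCl (1 equiv), THF, −20 → 0 °C; aq. NH4Cl
Reagents that add atoms: methylmagnesium bromide, C[Mg]Br
Why: Grignard 1,2-addition (LaCl3·2LiCl suppresses enolisation; one equivalent of MeMgBr parks the malonate as its unreactive magnesium enolate) occurs on the ketone face anti to the adjacent side chain, as in related trans-2,3-disubstituted cyclopentanones, so the new hydroxyl is cis to that chain.

**Step 5**
Reactants: 11 diisopropyl 2-{[(1S,2R,5R)-2-hydroxy-2-methyl-5-(prop-1-en-2-yl)cyclopentyl]methyl}propanedioate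
Product: 12 propan-2-yl ester of (1R,3aR,4S,6S,7aS)-1,4-dihydroxy-1,4-dimethyloctahydro-1H-indene-6,6-dicarboxylic acid 6,4-lactone (axial carboxyl lactonised onto the axial C4 oxygen; equatorial CO2iPr)
Conditions: Mn(OAc)2·4H2O (10 mol %), NaOAc (0.3 M), AcOH, 60 °C, undivided cell, graphite-felt anode, Pt cathode, constant current, 2.4 F mol−1
Reagents that add atoms: none
Why: Proposed new method: manganese-electrocatalysed dehydrogenative C–H/alkene carbolactonisation, in which anodically regenerated trivalent manganese acetate oxidises the malonate (through its manganese enolate) to the malonyl radical, this adds 6-endo-trig to the CH2 end of the isopropenyl group through a chair transition state with both cyclopentane bonds equatorial (trans ring fusion), the tertiary C4 radical is oxidised (trivalent manganese or anode) to the cation, and the 1,3-diaxial ester carbonyl captures it from the axial face before acetate removes the isopropyl group, so that the C5–C6 bond, the quaternary carbon, the C4–O stereocentre (4S) and the differentiation of the two carboxyls are set in one operation while the cathode releases H2; the closest known reaction type is the stoichiometric Mn(OAc)3 oxidative free-radical cyclisation with lactone termination together with manganese-mediated anodic alkene functionalisation, not yet shown as a catalytic 6-endo carbolactonisation building a bridged lactone on a quaternary carbon.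

**Step 6**
Reactants: 13 3-methylbutan-2-one; 14 ethyl acetate
Product: 15 5-methylhexane-2,4-dione
Conditions: NaH (2.2 equiv), THF, reflux; aq. HCl
Reagents that add atoms: none
Why: Crossed Claisen condensation; acylation occurs at the methyl group because only that product forms a stabilised diketonate.

**Step 7**
Reactants: 15 5-methylhexane-2,4-dione; 16 1-bromo-3-methylbut-2-ene (prenyl bromide)
Product: 17 2,9-dimethyldec-8-ene-3,5-dione
Conditions: LiN(iPr)2 (2.1 equiv), THF, −78 → 0 °C; then 16, −78 °C → rt; aq. NH4Cl
Reagents that add atoms: none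
Why: Dianion (Hauser–Weiler-type) γ-alkylation, in which the more basic terminal methyl carbanion of the 1,3-diketone dianion, not the central carbon or the isopropyl methine, displaces the allylic bromide (SN2).

**Step 8**
Reactants: 12 bridged lactone ester; 17 2,9-dimethyldec-8-ene-3,5-dione
Product: 18 propan-2-yl (1R,3aR,4S,6R,7aS)-1,4-dihydroxy-1,4-dimethyl-6-[6-methyl-2-(3-methylbut-2-en-1-yl)-3,5-dioxoheptanoyl]octahydro-1H-indene-6-carboxylate
Conditions: 17 (2.5 equiv), LiN(iPr)2 (5 equiv), THF, −78 → 0 °C; then 12, −78 → −20 °C; aq. NH4Cl (excess 17 recovered)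
Reagents that add atoms: none
Why: Harris-type C-acylation of a β-diketone dianion, in which the terminal carbanion opens the strained s-cis bicyclic γ-lactone in preference to the neopentyl-type isopropyl ester, so the prenyl-bearing carbon becomes attached to the axial carbonyl syn to the C4 hydroxyl and the sense of the future spiro centre is fixed (the new CH(prenyl) centre is an enolisable mixture that converges in step 9).

**Step 9**
Reactants: 18 triketo ester
Product: 19 mono-prenyl spiro acylphloroglucinol (ring A = enolised 4'-isobutyryl-2'-prenylcyclohexane-1',3',5'-trione spiro-fused at C6' to the (1R,3aR,4S,7aS)-1,4-dihydroxy-1,4-dimethylhydrindane; C1' syn to the C4 hydroxyl)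
Conditions: KOtBu (4 equiv), tBuOH–THF, 0 → 50 °C; 1 M HCl
Reagents that add atoms: none
Why: Intramolecular Claisen (Dieckmann-type, polyketide-like) condensation under equilibrating conditions, in which the doubly activated carbon C4' attacks the equatorial isopropyl ester to close six-membered ring A, the stable triketone enolate being the thermodynamic sink (O-acylated enol lactones revert) and no stereocentre being touched.

**Step 10**
Reactants: 20 3-methylbut-2-en-1-ol (prenol)
Product: 21 methyl 3-methylbut-2-en-1-yl carbonate
Conditions: ClCO2Me (1.2 equiv), pyridine, CH2Cl2, 0 °C → rt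
Reagents that add atoms: methyl chloroformate, COC(=O)Cl
Why: Acylation of the allylic alcohol by the chloroformate (carbonate formation); no stereochemistry involved.

**Step 11**
Reactants: 19 mono-prenyl spiro acylphloroglucinol; 21 methyl 3-methylbut-2-en-1-yl carbonate
Product: 22 target
Conditions: Pd(PPh3)4 (5 mol %), 21 (1.2 equiv), THF, 40 °C
Reagents that add atoms: none
Why: Tsuji–Trost allylic alkylation with a zerovalent palladium catalyst, in which decarboxylation of the carbonate gives the prenyl–palladium cation and methoxide, and the soft trione enolate attacks the unsubstituted allyl terminus through its only free ring carbon C2' (O-allylation is reversible), creating the gem-diprenyl quaternary carbon under near-neutral conditions that spare the tertiary alcohols and avoid retro-Claisen opening.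

**Compound list**
1 | cyclopent-2-en-1-one | O=C1C=CCC1 | starting material
2 | isopropenylmagnesium bromide (prop-1-en-2-ylmagnesium bromide) | CC(=C)[Mg]Br | starting material
3 | B-isopropenyl-9-BBN, 9-(prop-1-en-2-yl)-9-borabicyclo[3.3.1]nonane | CC(=C)B1C2CCCC1CCC2 | intermediate
4 | boron enolate, 9-{[(3R)-3-(prop-1-en-2-yl)cyclopent-1-en-1-yl]oxy}-9-borabicyclo[3.3.1]nonane | CC(=C)[C@@H]1CCC(OB2C3CCCC2CCC3)=C1 | intermediate
5 | (2R,3R)-2-[(dimethylamino)methyl]-3-(prop-1-en-2-yl)cyclopentan-1-one (trans) | CN(C)C[C@H]1[C@@H](CCC1=O)C(C)=C | intermediate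
6 | malonic acid | OC(=O)CC(=O)O | starting material
7 | diisopropyl malonate (dipropan-2-yl propanedioate) | CC(C)OC(=O)CC(=O)OC(C)C | intermediate
8 | Mannich methiodide, [(1R,5R)-2-oxo-5-(prop-1-en-2-yl)cyclopentyl]-N,N,N-trimethylmethanaminium iodide | C[N+](C)(C)C[C@H]1[C@@H](CCC1=O)C(C)=C.[I-] | intermediate
9 | exo-methylene enone, (3S)-2-methylidene-3-(prop-1-en-2-yl)cyclopentan-1-one | C=C1[C@@H](CCC1=O)C(C)=C | intermediate
10 | diisopropyl 2-{[(1S,5R)-2-oxo-5-(prop-1-en-2-yl)cyclopentyl]methyl}propanedioate (trans) | CC(C)OC(=O)C(C(=O)OC(C)C)C[C@H]1[C@@H](CCC1=O)C(C)=C | intermediate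
11 | diisopropyl 2-{[(1S,2R,5R)-2-hydroxy-2-methyl-5-(prop-1-en-2-yl)cyclopentyl]methyl}propanedioate (OH cis to the malonylmethyl chain) | CC(C)OC(=O)C(C(=O)OC(C)C)C[C@H]1[C@@H](CC[C@@]1(C)O)C(C)=C | intermediate
12 | bridged lactone ester: propan-2-yl ester of (1R,3aR,4S,6S,7aS)-1,4-dihydroxy-1,4-dimethyloctahydro-1H-indene-6,6-dicarboxylic acid 6,4-lactone (trans-hydrindane; axial carboxyl lactonised onto the axial C4 oxygen) | O=C1[C@]2(C[C@H]3[C@@H](CC[C@@]3(C)O)[C@@](C)(O1)C2)C(=O)OC(C)C | intermediate
13 | 3-methylbutan-2-one | CC(C)C(C)=O | starting material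
14 | ethyl acetate | CCOC(C)=O | starting material
15 | 5-methylhexane-2,4-dione | CC(C)C(=O)CC(C)=O | intermediate
16 | 1-bromo-3-methylbut-2-ene (prenyl bromide) | CC(C)=CCBr | starting material
17 | 2,9-dimethyldec-8-ene-3,5-dione | CC(C)C(=O)CC(=O)CCC=C(C)C | intermediate
18 | propan-2-yl (1R,3aR,4S,6R,7aS)-1,4-dihydroxy-1,4-dimethyl-6-[6-methyl-2-(3-methylbut-2-en-1-yl)-3,5-dioxoheptanoyl]octahydro-1H-indene-6-carboxylate (side-chain CH(prenyl) centre unassigned, enolisable) | CC(C)C(=O)CC(=O)C(CC=C(C)C)C(=O)[C@]1(C[C@H]2[C@@H](CC[C@@]2(C)O)[C@@](C)(O)C1)C(=O)OC(C)C | intermediate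
19 | mono-prenyl spiro acylphloroglucinol (enol form; spiro carbon R, hydrindane 1R,3aR,4S,7aS; C1' oxygen syn to the C4 hydroxyl) | CC(C)=CCC1=C(O)[C@]2(C[C@H]3[C@@H](CC[C@@]3(C)O)[C@@](C)(O)C2)C(=O)C(C(=O)C(C)C)=C1O | intermediate
20 | 3-methylbut-2-en-1-ol (prenol) | CC(C)=CCO | starting material
21 | methyl 3-methylbut-2-en-1-yl carbonate | COC(=O)OCC=C(C)C | intermediate
22 | target | CC(C)=CCC1(CC=C(C)C)C(=O)[C@]2(C[C@H]3[C@@H](CC[C@@]3(C)O)[C@@](C)(O)C2)C(=O)C(C(=O)C(C)C)=C1O | target

**Step count**
Total: 11 steps. Longest linear sequence: 7 steps (1 → 3 → 4 → 5 → 8 → 9 → 11; the malonate path 2 → 3 → … is equally long), which is below two thirds of 11.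

**Three steps most likely to fail, with fallbacks**

Step 1 (transfer of the alkenyl group from 9-BBN to rhodium and trapping of the boron enolate are precedented for aryl groups but not for this reagent). The fallback sets out from 1 and 2 and comes back at 5. A Feringa-type asymmetric conjugate addition of 2 to 1 with a monovalent copper catalyst (CuBr·SMe2 5 mol %, Josiphos-type ferrocenyl diphosphine enantiomer giving 3R, Me3SiCl, tBuOMe, −75 °C) gives the silyl enol ether trimethyl{[(3R)-3-(prop-1-en-2-yl)cyclopent-1-en-1-yl]oxy}silane F1. F1 reacts with CH2=NMe2+ I− in CH2Cl2 (silyl enol ether Mannich reaction) to give 5. This replaces the boron nucleophile and rhodium catalyst by a Grignard reagent and copper.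

Step 5 (the proposed new electrocatalytic carbolactonisation; risks are slow malonate oxidation, elimination of the C4 cation, or anodic side reactions). The fallback uses known chemistry, sets out from 11 and comes back at 12. Iodination of the sodium enolate (NaH, then N-iodosuccinimide, THF, −78 °C) gives the iodomalonate diisopropyl 2-iodo-2-{[(1S,2R,5R)-2-hydroxy-2-methyl-5-(prop-1-en-2-yl)cyclopentyl]methyl}propanedioate F2. Curran-type iodine atom-transfer radical cyclisation (Bu3SnSnBu3 10 mol %, sunlamp, benzene, 80 °C) gives the 6-endo tertiary iodide diisopropyl (1R,3aR,7aS)-1-hydroxy-4-iodo-1,4-dimethyloctahydro-6H-indene-6,6-dicarboxylate F3 as a C4 epimer mixture. Heating F3 in DMF at 100 °C (or AgOTf, CH2Cl2) ionises it, and the axial ester lactonises with loss of the isopropyl group to give 12.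

Step 8 (the dianion must choose the lactone over the isopropyl ester; attack at the ester would lead to the spiro epimer). The fallback sets out from 12 and comes back at 18. Aminolysis of the lactone with Me2AlN(OMe)Me (from AlMe3 and MeNHOMe·HCl, CH2Cl2, 0 °C → rt; the hindered ester is inert) gives the Weinreb amide propan-2-yl (1R,3aR,4S,6R,7aS)-1,4-dihydroxy-6-[methoxy(methyl)carbamoyl]-1,4-dimethyloctahydro-1H-indene-6-carboxylate F4. Silylation of both tertiary alcohols (Me3SiOTf, 2,6-lutidine, CH2Cl2, −78 °C) gives the bis(trimethylsilyl) ether propan-2-yl (1R,3aR,4S,6R,7aS)-6-[methoxy(methyl)carbamoyl]-1,4-dimethyl-1,4-bis(trimethylsilyloxy)octahydro-1H-indene-6-carboxylate F5. The dianion of 17 (LiN(iPr)2, THF, −78 °C) acylates at the Weinreb amide only (chelated adduct), and work-up with aqueous citric acid, which also removes both silyl groups, gives 18.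

**Further compounds**
F1 | step 1 | trimethyl{[(3R)-3-(prop-1-en-2-yl)cyclopent-1-en-1-yl]oxy}silane | CC(=C)[C@@H]1CCC(O[Si](C)(C)C)=C1
F2 | step 5 | diisopropyl 2-iodo-2-{[(1S,2R,5R)-2-hydroxy-2-methyl-5-(prop-1-en-2-yl)cyclopentyl]methyl}propanedioate | CC(C)OC(=O)C(I)(C[C@H]1[C@@H](CC[C@@]1(C)O)C(C)=C)C(=O)OC(C)C
F3 | step 5 | diisopropyl (1R,3aR,7aS)-1-hydroxy-4-iodo-1,4-dimethyloctahydro-6H-indene-6,6-dicarboxylate (C4 epimer mixture) | CC(C)OC(=O)C1(C(=O)OC(C)C)C[C@H]2[C@@H](CC[C@@]2(C)O)C(C)(I)C1
F4 | step 8 | propan-2-yl (1R,3aR,4S,6R,7aS)-1,4-dihydroxy-6-[methoxy(methyl)carbamoyl]-1,4-dimethyloctahydro-1H-indene-6-carboxylate | CON(C)C(=O)[C@]1(C[C@H]2[C@@H](CC[C@@]2(C)O)[C@@](C)(O)C1)C(=O)OC(C)C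
F5 | step 8 | propan-2-yl (1R,3aR,4S,6R,7aS)-6-[methoxy(methyl)carbamoyl]-1,4-dimethyl-1,4-bis(trimethylsilyloxy)octahydro-1H-indene-6-carboxylate | CON(C)C(=O)[C@]1(C[C@H]2[C@@H](CC[C@@]2(C)O[Si](C)(C)C)[C@@](C)(O[Si](C)(C)C)C1)C(=O)OC(C)C
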